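**Strategy.** Ring A is numbered as a 5,6,7,8-tetrahydrochromone, the second chromone with primes. The bridge is disconnected at C7–O6′ (epoxide opening), leaving a 5-aryloxy-6-hydroxy-5,6-dihydrochromone. This is made in one operation from two chromone halves. C6–H of a 2-(3-silyloxypropenyl)-3-formyl-γ-pyrone is the ε-position of a doubly vinylogous 1,3-dicarbonyl (C4=O, C5=O), so base gives the oxido-triene C6=C7–C8=C8a–C4a=C5–O⁻. A 6π closure forms C5–C6 and closes the carbocycle, and the C5 alkoxide then displaces fluoride from C7′, para to the C4′ carbonyl of a 7-fluorochromone. The precursor is an achiral open-chain dienal; C7 and C8 follow from a directed epoxidation.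

Key step: step 10

Remark: O5 is the oxygen on C5; compounds 1, 3, 7, 12 and 15 are taken as commercial; 20 to 23 are racemic (one enantiomer drawn) and the enantiomer series is selected in step 12.

**Step 1**
Reactants: 1 4-(4-methoxyphenyl)but-1-yne
Product: 2 5-(4-methoxyphenyl)pent-2-ynoic acid
Conditions: n-BuLi, THF, –78 °C; CO2, –78 to 0 °C; then 1 M HCl
Reagents that add atoms: carbon dioxide, O=C=O
Why: Deprotonation of the terminal alkyne and carboxylation of the lithium acetylide (acetylide carboxylation) should give the ynoic acid; no stereocentre is involved.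

**Step 2**
Reactants: 2 5-(4-methoxyphenyl)pent-2-ynoic acid; 3 N-methoxy-N-methyl-3-oxobutanamide
Product: 6 N-methoxy-6-[2-(4-methoxyphenyl)ethyl]-N,2-dimethyl-4-oxo-4H-pyran-3-carboxamide, via acid chloride 4 (not isolated), via triketo amide 5 (not isolated)
Conditions: (COCl)2, DMF (cat.), CH2Cl2, 0 °C to rt; then 3, MgCl2, pyridine, CH2Cl2, 0 °C to rt; then DBU (cat.), rt
Reagents that add atoms: none
Why: Magnesium-mediated soft enolisation should C-acylate the β-keto amide with the alkynoyl chloride, and the acetyl enol oxygen of 5 then adds 6-endo-dig to the ynone (classical γ-pyrone synthesis from alkynoyl chlorides and 1,3-dicarbonyl compounds), fixing the 2-methyl, 3-carboxamide and 6-arylethyl pattern.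

**Step 3**
Reactants: 6 N-methoxy-6-[2-(4-methoxyphenyl)ethyl]-N,2-dimethyl-4-oxo-4H-pyran-3-carboxamide; 7 (tert-butyldimethylsilyloxy)acetaldehyde
Product: 8 2-[3-(tert-butyldimethylsilyloxy)-2-hydroxypropyl]-N-methoxy-6-[2-(4-methoxyphenyl)ethyl]-N-methyl-4-oxo-4H-pyran-3-carboxamide
Conditions: LiN(SiMe3)2, THF, –78 °C; 7, –78 °C; then AcOH
Reagents that add atoms: none
Why: The 2-methyl group, vinylogous to both the ring ketone and the 3-carboxamide, should be lithiated selectively and add to the aldehyde (vinylogous aldol addition); the new carbinol centre forms as a racemate and is removed in step 4.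

**Step 4**
Reactants: 8 2-[3-(tert-butyldimethylsilyloxy)-2-hydroxypropyl]-N-methoxy-6-[2-(4-methoxyphenyl)ethyl]-N-methyl-4-oxo-4H-pyran-3-carboxamide
Product: 10 2-[(E)-3-(tert-butyldimethylsilyloxy)prop-1-enyl]-N-methoxy-6-[2-(4-methoxyphenyl)ethyl]-N-methyl-4-oxo-4H-pyran-3-carboxamide, via mesylate 9 (not isolated)
Conditions: MsCl, Et3N, CH2Cl2, 0 °C; then DBU, rt
Reagents that add atoms: none
Why: Mesylation and E1cB elimination through the vinylogous enolate should give the alkene conjugated to the pyranone, the (E)-isomer being favoured thermodynamically.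

**Step 5**
Reactants: 10 2-[(E)-3-(tert-butyldimethylsilyloxy)prop-1-enyl]-N-methoxy-6-[2-(4-methoxyphenyl)ethyl]-N-methyl-4-oxo-4H-pyran-3-carboxamide
Product: 11 2-[(E)-3-(tert-butyldimethylsilyloxy)prop-1-enyl]-6-[2-(4-methoxyphenyl)ethyl]-4-oxo-4H-pyran-3-carbaldehyde
Conditions: i-Bu2AlH (1.2 equiv), THF, –78 °C; then aqueous potassium sodium tartrate
Reagents that add atoms: none
Why: Weinreb amide reduction should stop at the aldehyde through the chelated tetrahedral aluminate, the vinylogous-ester carbonyl of the pyranone being much less electrophilic.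

**Step 6**
Reactants: 12 3-fluoro-4-methoxyphenol
Product: 14 1-(4-fluoro-2-hydroxy-5-methoxyphenyl)ethan-1-one, via aryl acetate 13 (not isolated)
Conditions: Ac2O, MeSO3H, 25 °C then 80 °C
Reagents that add atoms: acetic anhydride, CC(=O)OC(C)=O
Why: O-Acetylation and acid-mediated Fries rearrangement should place the acetyl group ortho to the hydroxyl and para to fluorine, since the para position is blocked by methoxy and the other ortho position is flanked by fluorine.

**Step 7**
Reactants: 14 1-(4-fluoro-2-hydroxy-5-methoxyphenyl)ethan-1-one; 15 ethyl 3-phenylpropanoate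
Product: 17 7-fluoro-6-methoxy-2-(2-phenylethyl)-4H-chromen-4-one, via diketone 16 (not isolated)
Conditions: NaH (3.5 equiv), THF, reflux; then conc. HCl, AcOH, 90 °C
Reagents that add atoms: none
Why: Claisen condensation of the acetophenone with the ester and acid cyclodehydration of the o-hydroxyaryl 1,3-diketone is the standard chromone synthesis; the phenoxide deactivates the ring so that ethoxide should not displace fluoride.

**Step 8**
Reactants: 17 7-fluoro-6-methoxy-2-(2-phenylethyl)-4H-chromen-4-one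
Product: 18 7-fluoro-6-hydroxy-2-(2-phenylethyl)-4H-chromen-4-one
Conditions: BBr3, CH2Cl2, –78 to 0 °C; then H2O
Reagents that add atoms: none
Why: Lewis-acid cleavage of the aryl methyl ether (BBr3 demethylation) should leave the chromone and the aryl fluoride untouched.

**Step 9**
Reactants: 18 7-fluoro-6-hydroxy-2-(2-phenylethyl)-4H-chromen-4-one
Product: 19 6-(allyloxy)-7-fluoro-2-(2-phenylethyl)-4H-chromen-4-one
Conditions: allyl bromide, K2CO3, DMF, 25 °C
Reagents that add atoms: allyl bromide, C=CCBr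
Why: Williamson etherification masks O6′ so that the ring stays electron-poor and C7′–F remains activated for step 10.

**Step 10**
Reactants: 11 2-[(E)-3-(tert-butyldimethylsilyloxy)prop-1-enyl]-6-[2-(4-methoxyphenyl)ethyl]-4-oxo-4H-pyran-3-carbaldehyde; 19 6-(allyloxy)-7-fluoro-2-(2-phenylethyl)-4H-chromen-4-one
Product: 22 rac-(5R,6R)-5-{[6-(allyloxy)-4-oxo-2-(2-phenylethyl)-4H-chromen-7-yl]oxy}-6-(tert-butyldimethylsilyloxy)-2-[2-(4-methoxyphenyl)ethyl]-5,6-dihydro-4H-chromen-4-one, via potassium trienolate 20 (not isolated), via potassium alkoxide 21 (not isolated)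
Conditions: KN(SiMe3)2 (1.05 equiv), 18-crown-6, THF, –78 °C; then 19 (1.5 equiv), DMF, –40 to 25 °C; pH 7 buffer
Reagents that add atoms: none
Why: Proposed new method: KN(SiMe3)2 removes the ε-proton at C6 of 11, which is doubly vinylogous to the C4 ketone and the C5 aldehyde, to give trienolate 20, that is the 1-oxidohexatriene C6=C7–C8=C8a–C4a=C5–O(–); its thermal disrotatory 6π electrocyclisation (formally a 6-(enolendo)-exo-trig intramolecular vinylogous aldol addition) closes the six-membered carbocycle C4a–C5–C6–C7–C8–C8a through the new C5–C6 bond, and alkoxide 21 then forms the O5–C7′ bond by addition–elimination (SNAr) at the fluorine-bearing carbon of 19, para to the chromone carbonyl, no other ring being closed. The closest known reaction types are the electrocyclisation of hydroxy-o-quinodimethanes from o-alkyl aryl aldehydes, dienolate annulations of 2-methyl-3-acylchromones and tandem carbonyl-addition/SNAr etherification, but their combination on a γ-pyrone aldehyde has not been shown. Ring closure is reversible and 21 is the less stable partner, so the irreversible loss of fluoride must draw material through (Curtin–Hammett), and O-arylation of 20 at O5 followed by 6π closure of the neutral aryloxytriene would converge on the same product. C5 and C6 are created together: with the crown-complexed potassium cation the oxido group should lie inside (anti to the C4 carbonyl dipole) and the silyloxy group outside on the (E)-enol ether terminus, so disrotation places O5 and O6 trans, and the trans alkoxide should also be arylated faster because its oxygen is not flanked by a syn silyl ether; absolute configuration is not controlled and 22 is a racemate. The step needs arylation at O5 in preference to O4 or carbon of the trienolate and must avoid base-induced loss of the aryloxide from C5 with aromatisation of ring A, which the exact charge of base (none is left once potassium fluoride has formed), the low temperature and the hard, unhindered alkoxide oxygen are meant to secure.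

**Step 11**
Reactants: 22 rac-(5R,6R)-5-{[6-(allyloxy)-4-oxo-2-(2-phenylethyl)-4H-chromen-7-yl]oxy}-6-(tert-butyldimethylsilyloxy)-2-[2-(4-methoxyphenyl)ethyl]-5,6-dihydro-4H-chromen-4-one
Product: 23 rac-(5R,6R)-5-{[6-(allyloxy)-4-oxo-2-(2-phenylethyl)-4H-chromen-7-yl]oxy}-6-hydroxy-2-[2-(4-methoxyphenyl)ethyl]-5,6-dihydro-4H-chromen-4-one
Conditions: HF·pyridine, pyridine, THF, 0 °C
Reagents that add atoms: none
Why: Fluoride cleavage of the secondary silyl ether under buffered, non-basic conditions should free the C6 hydroxyl without forming an alkoxide, so that neither O5-to-O6 aryl migration (Smiles rearrangement) nor elimination is triggered and C5 and C6 are untouched.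

**Step 12**
Reactants: 23 rac-(5R,6R)-5-{[6-(allyloxy)-4-oxo-2-(2-phenylethyl)-4H-chromen-7-yl]oxy}-6-hydroxy-2-[2-(4-methoxyphenyl)ethyl]-5,6-dihydro-4H-chromen-4-one
Product: 24 (5R,6S,7S,8S)-5-{[6-(allyloxy)-4-oxo-2-(2-phenylethyl)-4H-chromen-7-yl]oxy}-7,8-epoxy-6-hydroxy-2-[2-(4-methoxyphenyl)ethyl]-5,6,7,8-tetrahydro-4H-chromen-4-one
Conditions: VO(Oi-Pr)3 (2 mol%), N,N′-bis(diphenylacetyl)-N,N′-dihydroxy-trans-cyclohexane-1,2-diamine (4 mol%, enantiomer matched to (5R,6R)-23), t-BuOOH (0.55 equiv), toluene, 0 °C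
Reagents that add atoms: tert-butyl hydroperoxide, CC(C)(C)OO
Why: Hydroxyl-directed vanadium-catalysed asymmetric epoxidation run as a kinetic resolution should epoxidise only the (5R,6R)-alcohol, delivering oxygen to the C7=C8 face syn to the C6 hydroxyl (cis-epoxy alcohol, anti to the 5-aryloxy group), which selects the enantiomer series and sets C8 and the precursor configuration of C7; the (5S,6S)-alcohol is left and separated.

**Step 13**
Reactants: 24 (5R,6S,7S,8S)-5-{[6-(allyloxy)-4-oxo-2-(2-phenylethyl)-4H-chromen-7-yl]oxy}-7,8-epoxy-6-hydroxy-2-[2-(4-methoxyphenyl)ethyl]-5,6,7,8-tetrahydro-4H-chromen-4-one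
Product: 26 (+)-4′-methoxyaquisinenone G, via phenol 25 (not isolated)
Conditions: Pd(PPh3)4 (5 mol%), morpholine, THF, 25 °C; then K2CO3 (0.2 equiv), MeOH, 25 °C
Reagents that add atoms: none
Why: Palladium-catalysed deallylation (Tsuji–Trost type) frees the C6′ phenol, whose phenoxide, held on the upper face by the O5–C7′ ether, should open the epoxide at C7 by 7-exo-tet SN2 attack anti to the epoxide oxygen (trans-diaxial opening, Fürst–Plattner rule), inverting C7 and leaving the C8 oxygen on the lower face as in the target.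

**Compound list**

1 | 4-(4-methoxyphenyl)but-1-yne | C#CCCc1ccc(OC)cc1 | starting material
2 | 5-(4-methoxyphenyl)pent-2-ynoic acid | OC(=O)C#CCCc1ccc(OC)cc1 | intermediate
3 | N-methoxy-N-methyl-3-oxobutanamide | CC(=O)CC(=O)N(C)OC | starting material
4 | 5-(4-methoxyphenyl)pent-2-ynoyl chloride | ClC(=O)C#CCCc1ccc(OC)cc1 | intermediate
5 | 2-acetyl-N-methoxy-7-(4-methoxyphenyl)-N-methyl-3-oxohept-4-ynamide | CC(=O)C(C(=O)N(C)OC)C(=O)C#CCCc1ccc(OC)cc1 | intermediate
6 | N-methoxy-6-[2-(4-methoxyphenyl)ethyl]-N,2-dimethyl-4-oxo-4H-pyran-3-carboxamide | Cc1oc(CCc2ccc(OC)cc2)cc(=O)c1C(=O)N(C)OC | intermediate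
7 | (tert-butyldimethylsilyloxy)acetaldehyde | O=CCO[Si](C)(C)C(C)(C)C | starting material
8 | 2-[3-(tert-butyldimethylsilyloxy)-2-hydroxypropyl]-N-methoxy-6-[2-(4-methoxyphenyl)ethyl]-N-methyl-4-oxo-4H-pyran-3-carboxamide (racemic carbinol) | CON(C)C(=O)c1c(CC(O)CO[Si](C)(C)C(C)(C)C)oc(CCc2ccc(OC)cc2)cc1=O | intermediate
9 | methanesulfonate of 8 | CON(C)C(=O)c1c(CC(OS(C)(=O)=O)CO[Si](C)(C)C(C)(C)C)oc(CCc2ccc(OC)cc2)cc1=O | intermediate
10 | 2-[(E)-3-(tert-butyldimethylsilyloxy)prop-1-enyl]-N-methoxy-6-[2-(4-methoxyphenyl)ethyl]-N-methyl-4-oxo-4H-pyran-3-carboxamide | CON(C)C(=O)c1c(/C=C/CO[Si](C)(C)C(C)(C)C)oc(CCc2ccc(OC)cc2)cc1=O | intermediate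
11 | 2-[(E)-3-(tert-butyldimethylsilyloxy)prop-1-enyl]-6-[2-(4-methoxyphenyl)ethyl]-4-oxo-4H-pyran-3-carbaldehyde | O=Cc1c(/C=C/CO[Si](C)(C)C(C)(C)C)oc(CCc2ccc(OC)cc2)cc1=O | intermediate
12 | 3-fluoro-4-methoxyphenol | COc1ccc(O)cc1F | starting material
13 | 3-fluoro-4-methoxyphenyl acetate | CC(=O)Oc1ccc(OC)c(F)c1 | intermediate
14 | 1-(4-fluoro-2-hydroxy-5-methoxyphenyl)ethan-1-one | CC(=O)c1cc(OC)c(F)cc1O | intermediate
15 | ethyl 3-phenylpropanoate | CCOC(=O)CCc1ccccc1 | starting material
16 | 1-(4-fluoro-2-hydroxy-5-methoxyphenyl)-5-phenylpentane-1,3-dione | O=C(CC(=O)CCc1ccccc1)c1cc(OC)c(F)cc1O | intermediate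
17 | 7-fluoro-6-methoxy-2-(2-phenylethyl)-4H-chromen-4-one | COc1cc2c(=O)cc(CCc3ccccc3)oc2cc1F | intermediate
18 | 7-fluoro-6-hydroxy-2-(2-phenylethyl)-4H-chromen-4-one | Oc1cc2c(=O)cc(CCc3ccccc3)oc2cc1F | intermediate
19 | 6-(allyloxy)-7-fluoro-2-(2-phenylethyl)-4H-chromen-4-one | C=CCOc1cc2c(=O)cc(CCc3ccccc3)oc2cc1F | intermediate
20 | potassium trienolate of 11 (1-oxidohexatriene form, reactive geometry drawn) | [K+].[O-]/C=C1/C(=O)C=C(CCc2ccc(OC)cc2)O/C1=C/C=C/O[Si](C)(C)C(C)(C)C | intermediate
21 | rac-potassium (5R,6R)-6-(tert-butyldimethylsilyloxy)-2-[2-(4-methoxyphenyl)ethyl]-4-oxo-5,6-dihydro-4H-chromen-5-olate (5,6-trans) | [K+].COc1ccc(CCc2cc(=O)c3c(o2)C=C[C@@H](O[Si](C)(C)C(C)(C)C)[C@@H]3[O-])cc1 | intermediate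
22 | rac-(5R,6R)-5-{[6-(allyloxy)-4-oxo-2-(2-phenylethyl)-4H-chromen-7-yl]oxy}-6-(tert-butyldimethylsilyloxy)-2-[2-(4-methoxyphenyl)ethyl]-5,6-dihydro-4H-chromen-4-one (5,6-trans, racemate) | COc1ccc(CCc2cc(=O)c3c(o2)C=C[C@@H](O[Si](C)(C)C(C)(C)C)[C@@H]3Oc2cc3oc(CCc4ccccc4)cc(=O)c3cc2OCC=C)cc1 | intermediate
23 | rac-(5R,6R)-5-{[6-(allyloxy)-4-oxo-2-(2-phenylethyl)-4H-chromen-7-yl]oxy}-6-hydroxy-2-[2-(4-methoxyphenyl)ethyl]-5,6-dihydro-4H-chromen-4-one (5,6-trans, racemate) | COc1ccc(CCc2cc(=O)c3c(o2)C=C[C@@H](O)[C@@H]3Oc2cc3oc(CCc4ccccc4)cc(=O)c3cc2OCC=C)cc1 | intermediate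
24 | (5R,6S,7S,8S)-5-{[6-(allyloxy)-4-oxo-2-(2-phenylethyl)-4H-chromen-7-yl]oxy}-7,8-epoxy-6-hydroxy-2-[2-(4-methoxyphenyl)ethyl]-5,6,7,8-tetrahydro-4H-chromen-4-one (epoxide cis to 6-OH, trans to 5-aryloxy) | COc1ccc(CCc2cc(=O)c3c(o2)[C@H]2O[C@H]2[C@@H](O)[C@@H]3Oc2cc3oc(CCc4ccccc4)cc(=O)c3cc2OCC=C)cc1 | intermediate
25 | (5R,6S,7S,8S)-7,8-epoxy-6-hydroxy-5-{[6-hydroxy-4-oxo-2-(2-phenylethyl)-4H-chromen-7-yl]oxy}-2-[2-(4-methoxyphenyl)ethyl]-5,6,7,8-tetrahydro-4H-chromen-4-one | COc1ccc(CCc2cc(=O)c3c(o2)[C@H]2O[C@H]2[C@@H](O)[C@@H]3Oc2cc3oc(CCc4ccccc4)cc(=O)c3cc2O)cc1 | intermediate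
26 | (+)-4′-methoxyaquisinenone G; ring-A centres (5R,6S,7R,8S), O5 bonded to C7′ and O7 to C6′ of the second chromone, 6-OH and 8-OH free | COc1ccc(CCc2cc(=O)c3c(o2)[C@@H](O)[C@@H]2Oc4cc5c(=O)cc(CCc6ccccc6)oc5cc4O[C@H]3[C@@H]2O)cc1 | target

**Summary**

Total steps: 13. Longest linear sequence: 9 steps (steps 1 to 5, then 10 to 13).

Steps most likely to fail:

1. Step 10 (bears the label). What may go wrong: arylation is slow because the cyclised alkoxide is only a minor equilibrium partner of the trienolate; the trienolate is arylated at O4 or carbon; the 5,6-trans preference erodes; base removes the C6 proton of the product and the aryloxide is lost with aromatisation of ring A. Fallback with known chemistry, setting out from 11 and coming back at 22: soft enolisation of 11 with Et3SiOTf and Et3N in CH2Cl2 (–78 to 25 °C) should give the neutral 1-(triethylsilyloxy)triene F1, a silyl dienol ether that cannot revert to an enolate. Its thermal 6π electrocyclisation should give rac-(5R,6R)-6-(tert-butyldimethylsilyloxy)-2-[2-(4-methoxyphenyl)ethyl]-5-(triethylsilyloxy)-5,6-dihydro-4H-chromen-4-one F2, from which any cis isomer is removed by chromatography. The more labile triethylsilyl ether is then arylated with 19 by fluoride-catalysed silyl-ether SNAr (CsF, 18-crown-6, DMF, 40 °C) to give 22.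

2. Step 12. What may go wrong: the rate difference between the two enantiomers is too small, or the electron-poor diene is epoxidised too slowly, so that 24 is obtained with insufficient enantiomeric purity. Fallback, setting out from 23 and coming back at 24: acylative kinetic resolution of 23 with a chiral isothiourea catalyst (benzotetramisole, the enantiomer that acylates the (5S,6S)-alcohol), isobutyric anhydride and i-Pr2NEt in CHCl3 at 0 °C should convert the unwanted antipode into the (5S,6S)-isobutyrate F3. The recovered (5R,6R)-23 is then epoxidised with achiral VO(acac)2 and t-BuOOH, again syn to the hydroxyl, to give 24.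

3. Step 13. What may go wrong: the palladium catalyst ionises the epoxide, which is allylic to the pyranone double bond; morpholine opens the epoxide before the phenol is free; or base causes elimination at C7–C8. Fallback, setting out from 23 (the resolved (5R,6R)-alcohol from the fallback to step 12) and coming back at 26: the allyl ether is removed first, while no epoxide is present (Pd(PPh3)4, morpholine, THF), to give the phenol (5R,6R)-6-hydroxy-5-{[6-hydroxy-4-oxo-2-(2-phenylethyl)-4H-chromen-7-yl]oxy}-2-[2-(4-methoxyphenyl)ethyl]-5,6-dihydro-4H-chromen-4-one F4. Hydroxyl-directed peracid epoxidation (m-CPBA, NaHCO3, CH2Cl2, 0 °C) should then give 25, which closes to 26 with K2CO3 in MeOH.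

**Further compounds**

F1 | step 10 | 2-[(1E,3E)-4-(tert-butyldimethylsilyloxy)buta-1,3-dienylidene-type triene: 3-[(triethylsilyloxy)methylene]-2-[3-(tert-butyldimethylsilyloxy)allylidene]-6-[2-(4-methoxyphenyl)ethyl]-2,3-dihydro-4H-pyran-4-one (reactive geometry drawn) | CC[Si](CC)(CC)O/C=C1/C(=O)C=C(CCc2ccc(OC)cc2)O/C1=C/C=C/O[Si](C)(C)C(C)(C)C
F2 | step 10 | rac-(5R,6R)-6-(tert-butyldimethylsilyloxy)-2-[2-(4-methoxyphenyl)ethyl]-5-(triethylsilyloxy)-5,6-dihydro-4H-chromen-4-one | COc1ccc(CCc2cc(=O)c3c(o2)C=C[C@@H](O[Si](C)(C)C(C)(C)C)[C@@H]3O[Si](CC)(CC)CC)cc1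
F3 | step 12 | (5S,6S)-5-{[6-(allyloxy)-4-oxo-2-(2-phenylethyl)-4H-chromen-7-yl]oxy}-2-[2-(4-methoxyphenyl)ethyl]-4-oxo-5,6-dihydro-4H-chromen-6-yl 2-methylpropanoate | COc1ccc(CCc2cc(=O)c3c(o2)C=C[C@H](OC(=O)C(C)C)[C@H]3Oc2cc3oc(CCc4ccccc4)cc(=O)c3cc2OCC=C)cc1
F4 | step 13 | (5R,6R)-6-hydroxy-5-{[6-hydroxy-4-oxo-2-(2-phenylethyl)-4H-chromen-7-yl]oxy}-2-[2-(4-methoxyphenyl)ethyl]-5,6-dihydro-4H-chromen-4-one | COc1ccc(CCc2cc(=O)c3c(o2)C=C[C@@H](O)[C@@H]3Oc2cc3oc(CCc4ccccc4)cc(=O)c3cc2O)cc1
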